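## The problem

The target 17 is a 2-arylchromen-4-one: benzene ring A is fused to the pyranone ring C, which carries benzene ring B at C2. It has no stereocentre, so nothing has to be set in space and no centre can steer another; the whole difficulty is positional. Ring A is a phloroglucinol-type ring with hydroxyls at C5 and C7 and a 3-methylbut-2-enyl (prenyl) group at C8. Direct C-prenylation of such a ring does not tell C8 from C6, and 5-hydroxyflavones can exchange the two positions by opening and reclosing ring C (Wessely–Moser). Ring B is a resorcinol ring whose C5' carries a 2-methylbut-3-en-2-yl group, a quaternary benzylic carbon that no simple alkylation delivers. Four phenols and two olefins narrow the choice of reagents: strong acid can close the 7-OH onto the prenyl double bond or the 4'-OH onto the vinyl group, and hydrogenation, electrophilic halogen and oxidants attack the olefins. The enabling feature is that C5, C6, C7 and C8 of ring A form an acetate-type unit between C4a and C8a: C5 is at the carboxyl level, C6–C7 is an acetyl unit, and C8 is a former methylene that already bears the prenyl CH2. Ring A can therefore be grown on a pyranone that has an ester on one carbon and a 4-methylpent-3-enyl chain on the next.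

## Retrosynthesis

**17 from 16.** Only the two ring B acetals are removed at the end. The ring A hydroxyls need no protection because the ring-forming step delivers them as phenoxides. The ring B phenols must stay masked through organolithium and amide-base chemistry, and methoxymethyl ethers stand up to both. The forward step needs acid mild enough to leave both olefins alone.

**16 from 13 and 14.** The C7–C8 and C5–C6 bonds are cut, which takes ring A apart into the pyranone ester 13 and the two-carbon acyl donor 14. The neighbouring cuts through ring C (O1–C2, C2–C3 or C4–C4a) would leave an intact, fully substituted ring A whose C8 versus C6 prenylation would have to be controlled. Cutting ring A instead moves the prenyl group into an aliphatic chain, where its position is fixed by connectivity. The precursor 13 is a monocyclic pyranone with one fewer ring and no free phenol. The forward reaction must deprotonate the side-chain CH2 selectively, acetylate it on carbon, and close a Claisen condensation onto the ester.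

**13 from 10 and 8 (through 11 and 12).** The pyranone is opened at the ring oxygen–aryl carbon bond and at the C3–C4 bond, giving the keto ester 10 and the arylpropiolic acid 8, activated as chloride 11. An ynone is preferred to a 1,3,5-triketone because it is already at the pyranone oxidation level. Ring closure of 12 is then an isomerisation and needs no acid-driven dehydration, which the acetals and olefins would not like. The forward steps are C-acylation at the central carbon of a β-keto ester and a 6-endo-dig addition of the enol oxygen to the ynone.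

**10 from 9 and 2.** The bond between the two chain methylenes is cut; γ-alkylation of the acetoacetate dianion with prenyl bromide 2 makes it. The prenyl group of the target thus begins as a homoprenyl chain whose first CH2 becomes C8.

**8 from 7 from 6.** The carboxyl carbon is cut from the alkyne (acetylide carboxylation) and the alkyne is traced to aldehyde 6 by one-carbon homologation. This keeps ring B in the aldehyde series, where the starting material is cheap.

**6 from 5, 4, 3, and 1 with 2.** The bond from C5 of the benzaldehyde to the quaternary carbon is cut. A 2-methylbut-3-en-2-yl group ortho to a phenol is exactly what the aromatic Claisen rearrangement of an O-prenyl ether delivers, so 5 goes back to ether 4. Ether 4 comes from selective 4-O-prenylation of 1 and protection of O2, which removes the chelate that would otherwise steer the shift to C3. Both five-carbon groups of the target thus come from the same bromide 2.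

## Roads not taken

**Alternative 1:** Both C–prenyl bonds are cut to oxygen, leading to the 5,4'-bis(prenyl ether) A1 of a 7,2'-bis(methoxymethyl) flavone. On heating with the europium Lewis acid Eu(fod)3, the 5-O-prenyl group should travel via C6 to C8 (Claisen then Cope, arriving unrearranged), and the 4'-O-prenyl group should shift once to C5' (arriving inverted), giving A2.
- Merits: both side chains come late from one cheap reagent, and the flavone nucleus is made by routine chemistry. On step count this road is probably shorter than the chosen one.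
- Weak points: the ring A migration tends to partition between the 6-(2-methylbut-3-en-2-yl) stage and C8. The 4'-ether has no neighbouring carbonyl to bind the catalyst, so it needs harsher heating, at which reverse-prenyl phenols isomerise further. Alkylating the chelated 5-OH to reach A1 is itself awkward.
- Comparison: the chosen plan also uses one aromatic Claisen shift, but on the simple benzaldehyde 4 at the start, where an isomer costs little. It sets against the shorter count the fact that C8 is fixed by the carbon skeleton of 13 and not by a migration ratio.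

**Alternative 2:** Ring B is cut at C1'–C2' and C5'–C6', giving the 2-ethynylchromone A3 and the 1-methoxy-1,3-bis(silyloxy)diene A4 that carries the tertiary allyl group at its terminus. Cycloaddition followed by expulsion of the methoxy group from the ketal carbon would aromatise ring B and give A5.
- Merits: the quaternary carbon is placed by the diene, with no aromatic rearrangement and no C3'/C5' question, and the ring B phenols emerge free. In these two respects it is better than the chosen plan.
- Weak points: the diene terminus that must bond is neopentyl-like and hindered, a terminal alkyne activated only through the chromone is a modest dienophile, and bis(silyloxy)dienes are fragile. A3 also still requires an 8-prenylated 5,7-dioxygenated chromone, so the C6/C8 problem of ring A is untouched.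
- Comparison: the chosen plan sets against the cleaner ring B the fact that it solves the harder positional problem (ring A) by construction, and that its ring B chemistry is entirely conventional.

**Alternative 3:** Ring C is cut at C4–C4a, C8a–O1 and O1–C2. The aryne from the silyl triflate A6 would insert into the C–O bond of the propiolic acid 8 (the same acid the chosen route makes), and the resulting phenoxide would close onto the ynone to give the tetrakis(methoxymethyl) flavone A7.
- Merits: this is the most convergent road, since two finished halves meet in one flask. The C5 alkoxy group should direct the oxygen nucleophile to C8a as required.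
- Weak points: A6 is a hexasubstituted benzene whose preparation brings back the regiocontrolled prenylation of a phloroglucinol over many steps. The aryne is formed next to one olefin and in the presence of two more, so ene reactions are a risk. Four acetals must then be removed instead of two.
- Comparison: in convergence Alternative 3 is better. The chosen plan sets against it a ring A precursor made in one step from methyl acetoacetate.

Key step: step 9

Remark on the chemistry: 12 and 15 are written as keto tautomers although both will exist largely as enols or metal enolates; the single stereocentre of 15 is formed racemic and is destroyed in the same step.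

## Route

Step 1
Reactants: 1 2,4-dihydroxybenzaldehyde; 2 1-bromo-3-methylbut-2-ene (prenyl bromide)
Product: 3 2-hydroxy-4-[(3-methylbut-2-en-1-yl)oxy]benzaldehyde
Conditions: K2CO3 (1.1 equiv), acetone, rt → 50 °C
Reagents that add atoms: none
Why: Williamson etherification; the 2-OH is hydrogen-bonded to the aldehyde and is the weaker nucleophile, so the 4-OH should be alkylated selectively.

Step 2
Reactants: 3 2-hydroxy-4-[(3-methylbut-2-en-1-yl)oxy]benzaldehyde
Product: 4 2-(methoxymethoxy)-4-[(3-methylbut-2-en-1-yl)oxy]benzaldehyde
Conditions: MOMCl, i-Pr2NEt, CH2Cl2, 0 °C → rt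
Reagents that add atoms: chloromethyl methyl ether (MOMCl), COCCl
Why: Acetal protection of a phenol; masking O2 breaks the chelate that would otherwise direct the coming rearrangement to C3.

Step 3
Reactants: 4 2-(methoxymethoxy)-4-[(3-methylbut-2-en-1-yl)oxy]benzaldehyde
Product: 5 4-hydroxy-2-(methoxymethoxy)-5-(2-methylbut-3-en-2-yl)benzaldehyde
Conditions: PhNEt2, 190 °C, sealed tube, argon
Reagents that add atoms: none
Why: Aromatic Claisen rearrangement, a [3,3] shift that turns the O-prenyl ether into the C-bound tertiary allyl group and then enolises to the phenol; C5 is the open ortho position, whereas C3 lies between two oxygens and is too crowded for a quaternary carbon, and no stereocentre arises.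

Step 4
Reactants: 5 4-hydroxy-2-(methoxymethoxy)-5-(2-methylbut-3-en-2-yl)benzaldehyde
Product: 6 2,4-bis(methoxymethoxy)-5-(2-methylbut-3-en-2-yl)benzaldehyde
Conditions: NaH, DMF, 0 °C; MOMCl, 0 °C → rt
Reagents that add atoms: chloromethyl methyl ether (MOMCl), COCCl
Why: O-alkylation of a phenoxide; the phenol para to the aldehyde is acidic, and its sodium salt should take up the small chloromethyl ether despite the neighbouring quaternary carbon.

Step 5
Reactants: 6 2,4-bis(methoxymethoxy)-5-(2-methylbut-3-en-2-yl)benzaldehyde
Product: 7 1-ethynyl-2,4-bis(methoxymethoxy)-5-(2-methylbut-3-en-2-yl)benzene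
Conditions: MeC(O)C(N2)P(O)(OMe)2, K2CO3, MeOH, rt
Reagents that add atoms: dimethyl (1-diazo-2-oxopropyl)phosphonate, CC(=O)C(=[N+]=[N-])P(=O)(OC)OC
Why: Seyferth–Gilbert homologation in the Ohira–Bestmann form; the mild carbonate/methanol medium leaves acetals and olefins untouched, and aryl aldehydes without α-hydrogens are good substrates.

Step 6
Reactants: 7 1-ethynyl-2,4-bis(methoxymethoxy)-5-(2-methylbut-3-en-2-yl)benzene
Product: 8 3-[2,4-bis(methoxymethoxy)-5-(2-methylbut-3-en-2-yl)phenyl]prop-2-ynoic acid
Conditions: n-BuLi (1.05 equiv), THF, −78 °C; CO2, −78 °C → rt; 1 M HCl to pH 3, 0 °C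
Reagents that add atoms: carbon dioxide, O=C=O
Why: Carboxylation of a lithium acetylide; with one equivalent of base at −78 °C the alkyne C–H is removed far faster than the ring position between the two acetal oxygens, and the brief cold acidification spares the acetals.

Step 7
Reactants: 9 methyl acetoacetate; 2 1-bromo-3-methylbut-2-ene (prenyl bromide)
Product: 10 methyl 7-methyl-3-oxooct-6-enoate
Conditions: NaH, THF, 0 °C; n-BuLi, 0 °C; 2, 0 °C → rt; aq. NH4Cl
Reagents that add atoms: none
Why: γ-Alkylation of the acetoacetate dianion (Weiler alkylation); the more basic terminal carbanion reacts with the primary allylic bromide by SN2 substitution.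

Step 8
Reactants: 8 3-[2,4-bis(methoxymethoxy)-5-(2-methylbut-3-en-2-yl)phenyl]prop-2-ynoic acid; 10 methyl 7-methyl-3-oxooct-6-enoate
Product: 13 methyl 6-[2,4-bis(methoxymethoxy)-5-(2-methylbut-3-en-2-yl)phenyl]-2-(4-methylpent-3-en-1-yl)-4-oxo-4H-pyran-3-carboxylate, via acid chloride 11 (not isolated), via acylated keto ester 12 (not isolated)
Conditions: 1-chloro-N,N,2-trimethylprop-1-en-1-amine, CH2Cl2, 0 °C → rt; then 10, MgCl2, pyridine, CH2Cl2, 0 °C → rt; then K2CO3 (cat.), MeCN, rt
Reagents that add atoms: none
Why: The α-chloroenamine forms the acid chloride without free HCl; the magnesium chelate of the β-keto ester is then acylated on carbon (soft-enolisation C-acylation), and the ketone enol oxygen of 12 adds to the ynone in a 6-endo-dig oxa-Michael closure that gives the pyranone without any dehydration step.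

Step 9
Reactants: 13 methyl 6-[2,4-bis(methoxymethoxy)-5-(2-methylbut-3-en-2-yl)phenyl]-2-(4-methylpent-3-en-1-yl)-4-oxo-4H-pyran-3-carboxylate; 14 1-acetylimidazole
Product: 16 2-[2,4-bis(methoxymethoxy)-5-(2-methylbut-3-en-2-yl)phenyl]-5,7-dihydroxy-8-(3-methylbut-2-en-1-yl)-4H-chromen-4-one, via methyl ketone 15 (not isolated)
Conditions: LiN(i-Pr)2 (2.2 equiv), THF, −78 °C; 14 (1.1 equiv), −78 °C; LiN(i-Pr)2 (1.2 equiv), −78 → 0 °C; aq. NH4Cl
Reagents that add atoms: none
Why: Proposed new method: LiN(i-Pr)2 removes a proton from the CH2 attached to pyranone C2, which is acidified through the C2=C3 double bond by both the C4 carbonyl and the C3 ester; since C3 is fully substituted, the extended enolate can only be acylated at the exocyclic carbon, and 14 transfers acetyl to it with loss of imidazolide to give 15 (C7–C8 bond). The spare equivalent of amide takes the doubly activated methine proton of 15, and the second charge removes a methyl proton, so that the dianion carries its reactive carbon at the terminus. This carbon attacks the neighbouring ester carbonyl in a 6-exo-trig (enolexo) Claisen closure (C5–C6 bond), methoxide leaves and the cyclic triketone tautomer is deprotonated to the 5,7-diphenoxide, so that aromatisation of ring A drives the sequence. The closest known reaction type is the acylation of laterally lithiated ortho-toluates followed by intramolecular Claisen condensation to naphthalene-1,3-diols, and lateral lithiation of 2-alkyl-4-pyranones is known in its own right; joining the two on a 2-alkyl-4-pyranone-3-carboxylate is the untested part. No stereocentre is formed in 16; the one created at C8 in 15 is erased when that carbon becomes part of the arene. The selectivity needed is deprotonation in place of addition to the pyranone or the ester, secured by the hindered amide at −78 °C, and C- over O-acetylation, favoured by the lithium counter-ion and the acylimidazole; the positions of all ring A substituents follow from the connectivity of 13.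

Step 10
Reactants: 16 2-[2,4-bis(methoxymethoxy)-5-(2-methylbut-3-en-2-yl)phenyl]-5,7-dihydroxy-8-(3-methylbut-2-en-1-yl)-4H-chromen-4-one
Product: 17 2-[2,4-dihydroxy-5-(2-methylbut-3-en-2-yl)phenyl]-5,7-dihydroxy-8-(3-methylbut-2-en-1-yl)-4H-chromen-4-one (CNP0315714.0)
Conditions: 3 M aq. HCl, MeOH, 40–50 °C, short reaction time
Reagents that add atoms: none
Why: Acid-catalysed acetal solvolysis; aryl methoxymethyl ethers cleave under conditions that prenylated phenols normally tolerate, and the formaldehyde unit is carried off as its dimethyl acetal.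

## Compound list

1 | 2,4-dihydroxybenzaldehyde | O=Cc1ccc(O)cc1O | starting material
2 | 1-bromo-3-methylbut-2-ene (prenyl bromide) | CC(C)=CCBr | starting material
3 | 2-hydroxy-4-[(3-methylbut-2-en-1-yl)oxy]benzaldehyde | O=Cc1ccc(OCC=C(C)C)cc1O | intermediate
4 | 2-(methoxymethoxy)-4-[(3-methylbut-2-en-1-yl)oxy]benzaldehyde | COCOc1cc(OCC=C(C)C)ccc1C=O | intermediate
5 | 4-hydroxy-2-(methoxymethoxy)-5-(2-methylbut-3-en-2-yl)benzaldehyde | C=CC(C)(C)c1cc(C=O)c(OCOC)cc1O | intermediate
6 | 2,4-bis(methoxymethoxy)-5-(2-methylbut-3-en-2-yl)benzaldehyde | C=CC(C)(C)c1cc(C=O)c(OCOC)cc1OCOC | intermediate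
7 | 1-ethynyl-2,4-bis(methoxymethoxy)-5-(2-methylbut-3-en-2-yl)benzene | C=CC(C)(C)c1cc(C#C)c(OCOC)cc1OCOC | intermediate
8 | 3-[2,4-bis(methoxymethoxy)-5-(2-methylbut-3-en-2-yl)phenyl]prop-2-ynoic acid | C=CC(C)(C)c1cc(C#CC(=O)O)c(OCOC)cc1OCOC | intermediate
9 | methyl acetoacetate (methyl 3-oxobutanoate) | COC(=O)CC(C)=O | starting material
10 | methyl 7-methyl-3-oxooct-6-enoate | COC(=O)CC(=O)CCC=C(C)C | intermediate
11 | 3-[2,4-bis(methoxymethoxy)-5-(2-methylbut-3-en-2-yl)phenyl]prop-2-ynoyl chloride (not isolated) | C=CC(C)(C)c1cc(C#CC(Cl)=O)c(OCOC)cc1OCOC | intermediate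
12 | methyl 2-{3-[2,4-bis(methoxymethoxy)-5-(2-methylbut-3-en-2-yl)phenyl]prop-2-ynoyl}-7-methyl-3-oxooct-6-enoate (keto form shown, not isolated) | COC(=O)C(C(=O)CCC=C(C)C)C(=O)C#Cc1cc(C(C)(C)C=C)c(OCOC)cc1OCOC | intermediate
13 | methyl 6-[2,4-bis(methoxymethoxy)-5-(2-methylbut-3-en-2-yl)phenyl]-2-(4-methylpent-3-en-1-yl)-4-oxo-4H-pyran-3-carboxylate | COC(=O)c1c(CCC=C(C)C)oc(-c2cc(C(C)(C)C=C)c(OCOC)cc2OCOC)cc1=O | intermediate
14 | 1-acetylimidazole (N-acetylimidazole) | CC(=O)n1ccnc1 | starting material
15 | methyl 6-[2,4-bis(methoxymethoxy)-5-(2-methylbut-3-en-2-yl)phenyl]-2-(6-methyl-2-oxohept-5-en-3-yl)-4-oxo-4H-pyran-3-carboxylate (racemic, not isolated) | COC(=O)c1c(C(CC=C(C)C)C(C)=O)oc(-c2cc(C(C)(C)C=C)c(OCOC)cc2OCOC)cc1=O | intermediate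
16 | 2-[2,4-bis(methoxymethoxy)-5-(2-methylbut-3-en-2-yl)phenyl]-5,7-dihydroxy-8-(3-methylbut-2-en-1-yl)-4H-chromen-4-one | C=CC(C)(C)c1cc(-c2cc(=O)c3c(O)cc(O)c(CC=C(C)C)c3o2)c(OCOC)cc1OCOC | intermediate
17 | 2-[2,4-dihydroxy-5-(2-methylbut-3-en-2-yl)phenyl]-5,7-dihydroxy-8-(3-methylbut-2-en-1-yl)-4H-chromen-4-one (CNP0315714.0) | C=CC(C)(C)c1cc(-c2cc(=O)c3c(O)cc(O)c(CC=C(C)C)c3o2)c(O)cc1O | target

## Step count and risk

Total step count: 10. Longest linear sequence: 9 steps (steps 1–6, 8, 9 and 10, from 1); step 7 is a one-step branch.

**Step 9 (key step, the proposed new method).**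
- What may go wrong: proton transfer in place of acyl transfer is the most likely failure. The lithiated 13 can deprotonate the acetyl group of 14 or be quenched by the more acidic 15. If 15 does form, O-acetylation or retro-Claisen loss of the acetyl group may outrun the closure, because the second deprotonation has to occur next to an already delocalised anion.
- Fallback (known chemistry, a Baker–Venkataraman flavone synthesis; sets out from aldehyde 6, comes back at 17): Pinnick oxidation (NaClO2, NaH2PO4, 2-methylbut-2-ene) should give 2,4-bis(methoxymethoxy)-5-(2-methylbut-3-en-2-yl)benzoic acid F1. Carbodiimide esterification of F1 with 1-[2-hydroxy-4,6-bis(methoxymethoxy)-3-(3-methylbut-2-en-1-yl)phenyl]ethan-1-one F2 would give the aryl ester F3. F2 would be made from 2,4,6-trihydroxyacetophenone by C-prenylation with 2 and double methoxymethylation, with the hindered chelated hydroxyl next to the prenyl group expected to stay free. KOH in pyridine should move the aroyl group to carbon to give the 1,3-diketone F4. HCl in methanol then closes ring C by cyclodehydration and removes all four acetals to give 17.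
- Cost of the fallback: it gives up the positional certainty at C8, which is why it is only the reserve.

**Step 3.**
- What may go wrong: the [3,3] shift may go in part to C3. At this temperature the product may isomerise further (abnormal Claisen rearrangement through a spirocyclopropane dienone) or lose its five-carbon group thermally.
- Fallback (sets out from 1, comes back at 6): bromination (Br2, AcOH) gives 5-bromo-2,4-dihydroxybenzaldehyde F5, and double methoxymethylation gives 5-bromo-2,4-bis(methoxymethoxy)benzaldehyde F6. A ligand-controlled γ-selective Suzuki–Miyaura coupling of F6 with 3-methylbut-2-enylboronic acid pinacol ester (Pd(OAc)2, bulky biaryl dialkylphosphine, K3PO4) then forms the aryl–carbon bond at the tertiary allyl terminus and gives 6 without any rearrangement.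

**Step 8.**
- What may go wrong: the magnesium enolate of 10 may add in conjugate fashion to the ynoyl chloride or to the ynone just formed, or be acylated on oxygen. The closure may also take the 5-exo course.
- Fallback (sets out from 6 and 10, comes back at 13; avoids ynones): the benzoic acid F1 described above is condensed with Meldrum's acid (DCC, DMAP) to 5-{[2,4-bis(methoxymethoxy)-5-(2-methylbut-3-en-2-yl)phenyl](hydroxy)methylidene}-2,2-dimethyl-1,3-dioxane-4,6-dione F7. Keto ester 10 and pyrrolidine give methyl (2E)-7-methyl-3-(pyrrolidin-1-yl)octa-2,6-dienoate F8. Heating F7 with F8 in toluene releases the aroylketene F9 (not isolated). The enamine carbon attacks the ketene carbonyl, the enolate oxygen of the new aroylacetyl unit closes onto the iminium carbon, and loss of pyrrolidine gives 13.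

**Step 10.**
- What may go wrong: acid-catalysed addition of the 7-OH to the prenyl double bond (ring closure to a chroman), or of solvent to the same olefin, may compete with acetal cleavage.
- Fallback (change of ring B protecting group before ring A exists; sets out from 13, comes back at 17): HCl in methanol on 13 gives methyl 6-[2,4-dihydroxy-5-(2-methylbut-3-en-2-yl)phenyl]-2-(4-methylpent-3-en-1-yl)-4-oxo-4H-pyran-3-carboxylate F10. At this stage no phenol is within reach of the trisubstituted olefin. TBSCl and imidazole in DMF give the bis(tert-butyldimethylsilyl) ether F11. The annulation of step 9 with 14 then passes through the silylated methyl ketone F12 (not isolated) to the 2',4'-bis(tert-butyldimethylsilyl) flavone F13. Bu4NF buffered with AcOH in THF frees both phenols to give 17 without acid; any silyl ether lost earlier to liberated methoxide is of no consequence.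

## Further compounds

F1 | step 9 | 2,4-bis(methoxymethoxy)-5-(2-methylbut-3-en-2-yl)benzoic acid | C=CC(C)(C)c1cc(C(=O)O)c(OCOC)cc1OCOC
F2 | step 9 | 1-[2-hydroxy-4,6-bis(methoxymethoxy)-3-(3-methylbut-2-en-1-yl)phenyl]ethan-1-one | CC(=O)c1c(OCOC)cc(OCOC)c(CC=C(C)C)c1O
F3 | step 9 | 2-acetyl-3,5-bis(methoxymethoxy)-6-(3-methylbut-2-en-1-yl)phenyl 2,4-bis(methoxymethoxy)-5-(2-methylbut-3-en-2-yl)benzoate | C=CC(C)(C)c1cc(C(=O)Oc2c(CC=C(C)C)c(OCOC)cc(OCOC)c2C(C)=O)c(OCOC)cc1OCOC
F4 | step 9 | 1-[2,4-bis(methoxymethoxy)-5-(2-methylbut-3-en-2-yl)phenyl]-3-[2-hydroxy-4,6-bis(methoxymethoxy)-3-(3-methylbut-2-en-1-yl)phenyl]propane-1,3-dione | C=CC(C)(C)c1cc(C(=O)CC(=O)c2c(OCOC)cc(OCOC)c(CC=C(C)C)c2O)c(OCOC)cc1OCOC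
F5 | step 3 | 5-bromo-2,4-dihydroxybenzaldehyde | O=Cc1cc(Br)c(O)cc1O
F6 | step 3 | 5-bromo-2,4-bis(methoxymethoxy)benzaldehyde | COCOc1cc(OCOC)c(C=O)cc1Br
F7 | step 8 | 5-{[2,4-bis(methoxymethoxy)-5-(2-methylbut-3-en-2-yl)phenyl](hydroxy)methylidene}-2,2-dimethyl-1,3-dioxane-4,6-dione | C=CC(C)(C)c1cc(C(O)=C2C(=O)OC(C)(C)OC2=O)c(OCOC)cc1OCOC
F8 | step 8 | methyl (2E)-7-methyl-3-(pyrrolidin-1-yl)octa-2,6-dienoate | COC(=O)/C=C(/N1CCCC1)CCC=C(C)C
F9 | step 8 | 3-[2,4-bis(methoxymethoxy)-5-(2-methylbut-3-en-2-yl)phenyl]prop-1-ene-1,3-dione (aroylketene, not isolated) | C=CC(C)(C)c1cc(C(=O)C=C=O)c(OCOC)cc1OCOC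
F10 | step 10 | methyl 6-[2,4-dihydroxy-5-(2-methylbut-3-en-2-yl)phenyl]-2-(4-methylpent-3-en-1-yl)-4-oxo-4H-pyran-3-carboxylate | COC(=O)c1c(CCC=C(C)C)oc(-c2cc(C(C)(C)C=C)c(O)cc2O)cc1=O
F11 | step 10 | methyl 6-[2,4-bis(tert-butyldimethylsilyloxy)-5-(2-methylbut-3-en-2-yl)phenyl]-2-(4-methylpent-3-en-1-yl)-4-oxo-4H-pyran-3-carboxylate | COC(=O)c1c(CCC=C(C)C)oc(-c2cc(C(C)(C)C=C)c(O[Si](C)(C)C(C)(C)C)cc2O[Si](C)(C)C(C)(C)C)cc1=O
F12 | step 10 | methyl 6-[2,4-bis(tert-butyldimethylsilyloxy)-5-(2-methylbut-3-en-2-yl)phenyl]-2-(6-methyl-2-oxohept-5-en-3-yl)-4-oxo-4H-pyran-3-carboxylate (racemic, not isolated) | COC(=O)c1c(C(CC=C(C)C)C(C)=O)oc(-c2cc(C(C)(C)C=C)c(O[Si](C)(C)C(C)(C)C)cc2O[Si](C)(C)C(C)(C)C)cc1=O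
F13 | step 10 | 2-[2,4-bis(tert-butyldimethylsilyloxy)-5-(2-methylbut-3-en-2-yl)phenyl]-5,7-dihydroxy-8-(3-methylbut-2-en-1-yl)-4H-chromen-4-one | C=CC(C)(C)c1cc(-c2cc(=O)c3c(O)cc(O)c(CC=C(C)C)c3o2)c(O[Si](C)(C)C(C)(C)C)cc1O[Si](C)(C)C(C)(C)C
A1 | alternative 1 | 7-(methoxymethoxy)-2-{2-(methoxymethoxy)-4-[(3-methylbut-2-en-1-yl)oxy]phenyl}-5-[(3-methylbut-2-en-1-yl)oxy]-4H-chromen-4-one | CC(C)=CCOc1ccc(-c2cc(=O)c3c(OCC=C(C)C)cc(OCOC)cc3o2)c(OCOC)c1
A2 | alternative 1 | 5-hydroxy-2-[4-hydroxy-2-(methoxymethoxy)-5-(2-methylbut-3-en-2-yl)phenyl]-7-(methoxymethoxy)-8-(3-methylbut-2-en-1-yl)-4H-chromen-4-one | C=CC(C)(C)c1cc(-c2cc(=O)c3c(O)cc(OCOC)c(CC=C(C)C)c3o2)c(OCOC)cc1O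
A3 | alternative 2 | 2-ethynyl-5,7-bis(methoxymethoxy)-8-(3-methylbut-2-en-1-yl)-4H-chromen-4-one | C#Cc1cc(=O)c2c(OCOC)cc(OCOC)c(CC=C(C)C)c2o1
A4 | alternative 2 | [(1-methoxy-5,5-dimethylhepta-1,3,6-triene-1,3-diyl)bis(oxy)]bis(trimethylsilane) | COC(O[Si](C)(C)C)=CC(O[Si](C)(C)C)=CC(C)(C)C=C
A5 | alternative 2 | 2-[2,4-dihydroxy-5-(2-methylbut-3-en-2-yl)phenyl]-5,7-bis(methoxymethoxy)-8-(3-methylbut-2-en-1-yl)-4H-chromen-4-one | C=CC(C)(C)c1cc(-c2cc(=O)c3c(OCOC)cc(OCOC)c(CC=C(C)C)c3o2)c(O)cc1O
A6 | alternative 3 | 3,5-bis(methoxymethoxy)-2-(3-methylbut-2-en-1-yl)-6-(trimethylsilyl)phenyl trifluoromethanesulfonate | COCOc1cc(OCOC)c([Si](C)(C)C)c(OS(=O)(=O)C(F)(F)F)c1CC=C(C)C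
A7 | alternative 3 | 2-[2,4-bis(methoxymethoxy)-5-(2-methylbut-3-en-2-yl)phenyl]-5,7-bis(methoxymethoxy)-8-(3-methylbut-2-en-1-yl)-4H-chromen-4-one | C=CC(C)(C)c1cc(-c2cc(=O)c3c(OCOC)cc(OCOC)c(CC=C(C)C)c3o2)c(OCOC)cc1OCOC
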